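**Assumption:** epoxide 8 is made and used as the racemate, because both of its stereocentres are erased in step 5; 4-methoxybenzene-1,3-diol (1) is taken to be a catalogue compound.

## Structural features

The target 11 is an isoflavone: a 4H-chromen-4-one in which benzo ring A is fused through C4a and C8a to the γ-pyranone ring C, and ring B, a 3,4,5-trimethoxyphenyl group, is joined to C3 by a single bond. Ring A carries a methoxy group at C6 and the only free hydroxyl at C7, so the two arenes carry five oxygen substituents, four of them as methyl ethers. There is no stereocentre in 11; the only stereocentres on the way (the two oxirane carbons of 8, then C2 and C3 of 10) are adjacent pairs that are transient and erased again. The fragile parts are the pyranone, whose C2 accepts nucleophiles with ring opening and whose C2=C3 bond can be hydrogenated, and the C7 hydroxyl, which must be told apart from four methyl ethers without any dealkylating reagent. The real difficulty is therefore connectivity and oxygen differentiation: carbonyl condensation naturally gives the 1,3-diaryl three-carbon chain of a chalcone, whereas 11 has the 1,2-diaryl arrangement. The key step exploits the fact that C3 carries three carbon substituents at once, namely C4 (the ketone bound to C4a of ring A), C1' of ring B and C2 at the aldehyde oxidation level. This is exactly the array left behind when an aroyl group moves from the α to the β carbon of a chalcone epoxide. O1 then only has to be joined to C2, which an ortho phenol does without help.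

## Logic of the disconnections

**11 ⇒ 9 (through 10).** Ring C is opened at O1–C2, the C2=C3 unsaturation is traced back through 10 to loss of water, and the two benzyl–oxygen bonds at O7 and O8a are restored. The cut is made here because the forward condensation is downhill (a benzo-fused vinylogous ester forms) and because O7 can then travel as a benzyl ether, so no methyl ether ever has to be cleaved. The gain is an acyclic, enolized 1,3-dicarbonyl unit on a fully protected ring A. The forward step must remove two benzyl groups without reducing the enol, the aldehyde or the new C2=C3 bond; only O8a can reach C2, so O7 cannot compete.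

**9 ⇒ 8.** The C3–C4 bond is cut, C4 is put back on C2, and the oxygen on C2 is bridged to C3: a retro 1,2-acyl shift. This turns the branched 1,2-diaryl skeleton of 9 into the linear 1,3-diaryl skeleton of 8, which aldol chemistry delivers, with no change in carbon count. The forward step must ionise the oxirane only at the carbon bearing ring B, move the aroyl group and not hydride to that carbon, and leave benzyl and methyl ethers untouched.

**8 ⇒ 7.** The two C–O bonds of the oxirane are cut and one oxygen atom is removed. The reason is that the β carbon of 7 is electrophilic, so a nucleophilic oxidant installs the oxygen without touching the electron-rich arenes. Two stereocentres disappear. The forward step requires conjugate addition of hydroperoxide to a donor-substituted enone, and the oxygen ortho to the carbonyl must be masked, since a free phenol there would divert the oxidation to flavonol or aurone products.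

**7 ⇒ 5 + 6.** The Cα=Cβ double bond of 7 (the later C2 and C3) is cut by a retro-aldol condensation. This divides the molecule into its ring A half and its ring B half, each with all its oxygen substituents in place. The forward step needs an enolisable methyl ketone and an aldehyde with no α hydrogen, and both phenols of ring A must be capped so that no phenoxide deactivates the ketone.

**5 ⇒ 3 + 4.** Both O–CH2 bonds of the benzyl ethers are cut. One group serves both phenols, goes on in one operation and comes off in one operation. The forward step must alkylate the hydrogen-bonded hydroxyl ortho to the carbonyl as well as the free one.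

**3 ⇒ 1 + 2.** The C4a–C4 bond between ring A and the acetyl group is cut. This leaves an arene whose three oxygens are already in the right places and already differentiated (one methyl ether, two hydroxyls). The forward acylation must go to the one ring position that is ortho to one hydroxyl and para to the other.

## Other disconnections considered

**Alternative 1:** Cuts C8a–O1, C4a–C4 and O1–C2, so that ring A arrives as an aryne and C2–C3–C4 with ring B as an acrylic acid.
- *Forward key step:* CsF would release the aryne from 4,5-dimethoxy-2-(trimethylsilyl)phenyl triflate A2 in the presence of (E)-3-methoxy-2-(3,4,5-trimethoxyphenyl)prop-2-enoic acid A3. The carboxylate oxygen and the acyl carbon would add across the triple bond (formal insertion into the acyl C–O bond). The resulting ortho phenoxide would then displace methoxide by addition–elimination to give 6,7-dimethoxy-3-(3,4,5-trimethoxyphenyl)chromen-4-one A1.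
- *In its favour:* three bonds and ring C form in one flask, the aryne is symmetrical so no regiochemistry arises, and the cascade is redox-neutral. In bond-forming economy and convergence it is better than the chosen plan, whose key step forms a single bond.
- *Against it here:* A1 carries a methyl ether at O7. The target would then need one of five methyl ethers removed selectively in the presence of a base-sensitive pyranone, and the crowded central methoxy group of ring B is the one Lewis acids tend to attack first. Replacing the O7 methyl by benzyl in the aryne would remove that problem but make the aryne unsymmetrical with almost no electronic bias, so a mixture of 6- and 7-regioisomers would be expected.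
- *Comparison:* on mechanism the two plans are equal in that neither has a stereochemical issue. On step count, A2 and A3 need about three steps each, so the longest sequence (about five) is comparable or slightly shorter, but the total is larger. The chosen plan is weaker in convergence but carries O7 differentiated from the first step, which is the decisive structural point.

**Alternative 2:** Cuts O1–C2 at the isoflavanone oxidation level.
- *Forward key step:* the deoxybenzoin 1-[4-(benzyloxy)-2-hydroxy-5-methoxyphenyl]-2-(3,4,5-trimethoxyphenyl)ethan-1-one A6 would be methylenated to the 2-aryl enone A5. Under mild base its C8a phenoxide would add to the terminal carbon (6-endo-trig oxa-Michael) to give racemic 7-(benzyloxy)-6-methoxy-3-(3,4,5-trimethoxyphenyl)chroman-4-one A4. Dehydrogenation and hydrogenolysis would lead to 11.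
- *In its favour:* A6 is two steps from 1 (acylation with the arylacetic acid, benzylation of the non-chelated hydroxyl). The ring closure needs no Lewis acid and no cationic intermediate, and O7 is differentiated throughout. On functional-group tolerance of the key step it is the equal or the better of the chosen plan.
- *Against it here:* A4 is one oxidation level too low. The late dehydrogenation has to act next to two very electron-rich arenes and a benzyl ether, where over-oxidation or hydroxylation at C3 can compete, and a stereocentre is made only to be destroyed.
- *Comparison:* both plans contain exactly one oxidation step (dehydrogenation there, epoxidation here), so they are equal in redox economy. The alternative is about five steps from 1 against six here, so it is better by one step. The chosen plan places its oxidation early on a robust intermediate and ends with a condensation; the alternative ends with an oxidation of the most electron-rich compound of its sequence.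

**Alternative 3:** Cuts C3–C1' and O1–C2, so that ring B arrives as a phenol and ring C is built from an enaminone.
- *Forward key step:* anodic oxidation of 2,6-dimethoxyphenol A9 in 1,1,1,3,3,3-hexafluoropropan-2-ol would give a para-electrophilic species. The α carbon of (E)-1-[4-(benzyloxy)-2-hydroxy-5-methoxyphenyl]-3-(dimethylamino)prop-2-en-1-one A8 would attack it, and the ring A phenol would close on the iminium carbon with loss of dimethylamine. The product would be 7-(benzyloxy)-3-(4-hydroxy-3,5-dimethoxyphenyl)-6-methoxychromen-4-one A7. Methylation of the ring B phenol and hydrogenolysis would then give 11.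
- *In its favour:* it is convergent, needs no halide or organometallic partner, uses no chemical oxidant, and makes two bonds and ring C in one operation. In convergence and atom economy of the key step it is better than the chosen plan, and the ring B hydroxyl of A7 can be methylated cleanly while O7 is still benzylated.
- *Against it here:* A8 has a trioxygenated ring A and should oxidise at a potential close to that of A9. Self-coupling of A9 and further oxidation of the phenolic product A7 are also plausible, so selectivity rests on a narrow potential window. An extra methylation is needed because the phenol must be free for the coupling.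
- *Comparison:* the alternative would need about six steps from 1 (acylation, benzylation, enaminone formation, electrolysis, methylation, hydrogenolysis), equal to the chosen plan. Structurally it is the more convergent. Mechanistically the chosen rearrangement has close analogy on 2'-benzyloxychalcone epoxides, whereas the anodic coupling would have to be extended to an unusually electron-rich enaminone.

Key step: step 5

## Route

**Step 1**
Reactants: 1 4-methoxybenzene-1,3-diol (4-methoxyresorcinol); 2 acetic acid
Product: 3 1-(2,4-dihydroxy-5-methoxyphenyl)ethan-1-one
Conditions: BF3·OEt2 (3 equiv), 2 as solvent, 90 °C; then aq NaOAc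
Reagents that add atoms: none
Why: Friedel–Crafts (Nencki-type) acylation at the only ring position that is ortho to one hydroxyl and para to the other and not flanked by two substituents. The product is held as a boron chelate of the ortho-hydroxy ketone, which should stop a second acylation, and BF3·OEt2 does not cleave the aryl methyl ether under these conditions.

**Step 2**
Reactants: 3 1-(2,4-dihydroxy-5-methoxyphenyl)ethan-1-one; 4 benzyl bromide
Product: 5 1-[2,4-bis(benzyloxy)-5-methoxyphenyl]ethan-1-one
Conditions: 4 (2.5 equiv), K2CO3, KI (cat.), DMF, 80 °C
Reagents that add atoms: none
Why: Double Williamson ether synthesis. The free para hydroxyl should react first; heating in DMF with iodide catalysis is chosen to alkylate the hydrogen-bonded ortho hydroxyl as well.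

**Step 3**
Reactants: 5 1-[2,4-bis(benzyloxy)-5-methoxyphenyl]ethan-1-one; 6 3,4,5-trimethoxybenzaldehyde
Product: 7 (E)-1-[2,4-bis(benzyloxy)-5-methoxyphenyl]-3-(3,4,5-trimethoxyphenyl)prop-2-en-1-one
Conditions: KOH (50% aq), EtOH/THF, rt
Reagents that add atoms: none
Why: Claisen–Schmidt condensation of a methyl ketone with a non-enolisable aldehyde. E1cB loss of water from the aldol should give the conjugated E alkene, and with both phenols capped no phenoxide deactivates the ketone.

**Step 4**
Reactants: 7 (E)-1-[2,4-bis(benzyloxy)-5-methoxyphenyl]-3-(3,4,5-trimethoxyphenyl)prop-2-en-1-one
Product: 8 rac-trans-[2,4-bis(benzyloxy)-5-methoxyphenyl][3-(3,4,5-trimethoxyphenyl)oxiran-2-yl]methanone ((2S,3R) enantiomer drawn)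
Conditions: 30% aq H2O2, 2 M NaOH, MeOH/THF, 0 °C to rt
Reagents that add atoms: hydrogen peroxide, OO
Why: Weitz–Scheffer nucleophilic epoxidation: hydroperoxide adds to the β carbon and the enolate closes the oxirane with loss of hydroxide. The enolate can rotate before closure, so the trans epoxide should result as a racemate; the benzyl ether on the ortho oxygen prevents Algar–Flynn–Oyamada cyclisation.

**Step 5**
Reactants: 8 rac-trans-[2,4-bis(benzyloxy)-5-methoxyphenyl][3-(3,4,5-trimethoxyphenyl)oxiran-2-yl]methanone
Product: 9 (Z)-1-[2,4-bis(benzyloxy)-5-methoxyphenyl]-3-hydroxy-2-(3,4,5-trimethoxyphenyl)prop-2-en-1-one (chelated enol of the keto aldehyde)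
Conditions: BF3·OEt2 (1.5 equiv), CH2Cl2, 0 °C, 15 min; then sat. aq NaHCO3
Reagents that add atoms: none
Why: BF3 coordinates the oxirane oxygen and the C–O bond at the benzylic carbon (the later C3) lengthens, because the developing positive charge is shared with ring B through its para methoxy group, whereas a cation at the other oxirane carbon would sit next to the carbonyl. The aroyl group then shifts with its bonding electrons from the α carbon to this benzylic carbon, which forms the C3–C4 bond, while the oxygen left on the α carbon becomes the aldehyde carbonyl of C2; this is a semipinacol (Meinwald-type) rearrangement, and the closest known reaction type is the BF3-promoted conversion of 2'-alkoxychalcone epoxides into 2-aryl-3-oxo-3-arylpropanals. No ring is closed and no stereocentre is made; the two oxirane stereocentres are erased, which is why racemic trans 8 suffices. Two selectivities are needed: opening at the ring B carbon, secured by the donor ring B against the acyl-destabilised alternative, and migration of acyl in preference to hydride, secured by the high migratory aptitude of the acyl group, whose carbonyl π system can bridge to the cationic centre. The product should settle as the hydrogen-bonded Z enol 9, which takes the acidic C3 hydrogen out of further reaction. Both phenols are benzyl ethers, so the ortho oxygen is a poor nucleophile towards the benzylic cation and cannot close a flavanonol ring without losing benzyl. Low temperature, a contact time of minutes and a bicarbonate quench are chosen to limit loss of the formyl group and capture of the cation by fluoride.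

**Step 6**
Reactants: 9 (Z)-1-[2,4-bis(benzyloxy)-5-methoxyphenyl]-3-hydroxy-2-(3,4,5-trimethoxyphenyl)prop-2-en-1-one
Product: 11 7-hydroxy-6-methoxy-3-(3,4,5-trimethoxyphenyl)-4H-chromen-4-one, via 2-hydroxyisoflavanone hemiacetal 10 (not isolated)
Conditions: H2 (1 atm), 10% Pd/C, EtOAc/MeOH, rt; filter; then conc. HCl (cat.), MeOH, 60 °C
Reagents that add atoms: none
Why: Hydrogenolysis of both benzyl ethers frees the C8a phenol, which adds to the aldehyde carbon (6-exo-trig hemiacetal formation) to give 10. Acid-catalysed dehydration then forms the O1–C2=C3 vinylogous ester of the chromenone, removing both transient stereocentres; the aryl methyl ethers are inert to both stages.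

## Compound list

1 | 4-methoxybenzene-1,3-diol (4-methoxyresorcinol) | COc1ccc(O)cc1O | starting material
2 | acetic acid | CC(=O)O | starting material
3 | 1-(2,4-dihydroxy-5-methoxyphenyl)ethan-1-one | COc1cc(C(C)=O)c(O)cc1O | intermediate
4 | benzyl bromide | BrCc1ccccc1 | starting material
5 | 1-[2,4-bis(benzyloxy)-5-methoxyphenyl]ethan-1-one | COc1cc(C(C)=O)c(OCc2ccccc2)cc1OCc1ccccc1 | intermediate
6 | 3,4,5-trimethoxybenzaldehyde | COc1cc(C=O)cc(OC)c1OC | starting material
7 | (E)-1-[2,4-bis(benzyloxy)-5-methoxyphenyl]-3-(3,4,5-trimethoxyphenyl)prop-2-en-1-one | COc1cc(C(=O)/C=C/c2cc(OC)c(OC)c(OC)c2)c(OCc2ccccc2)cc1OCc1ccccc1 | intermediate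
8 | rac-trans-[2,4-bis(benzyloxy)-5-methoxyphenyl][3-(3,4,5-trimethoxyphenyl)oxiran-2-yl]methanone, (2S,3R) enantiomer drawn | O=C(c1cc(OC)c(OCc2ccccc2)cc1OCc1ccccc1)[C@@H]1[C@H](O1)c1cc(OC)c(OC)c(OC)c1 | intermediate
9 | (Z)-1-[2,4-bis(benzyloxy)-5-methoxyphenyl]-3-hydroxy-2-(3,4,5-trimethoxyphenyl)prop-2-en-1-one | O/C=C(/c1cc(OC)c(OC)c(OC)c1)C(=O)c1cc(OC)c(OCc2ccccc2)cc1OCc1ccccc1 | intermediate
10 | 2,7-dihydroxy-6-methoxy-3-(3,4,5-trimethoxyphenyl)chroman-4-one (racemic, mixture of C2 epimers, configuration at C2 and C3 undefined; not isolated) | COc1cc2C(=O)C(c3cc(OC)c(OC)c(OC)c3)C(O)Oc2cc1O | intermediate
11 | 7-hydroxy-6-methoxy-3-(3,4,5-trimethoxyphenyl)-4H-chromen-4-one | COc1cc2c(=O)c(-c3cc(OC)c(OC)c(OC)c3)coc2cc1O | target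

## Step count and risk assessment

Total step count: 6. Longest linear sequence: 6 (from 1 to 11); 2, 4 and 6 are bought.

**Step 5 (key step).** The most likely failures are loss of the formyl group on extended contact with the Lewis acid, capture of the benzylic cation by fluoride, and attack of the ortho benzyloxy oxygen on the cation with loss of benzyl. The two meta methoxy groups of ring B withdraw inductively, so ionisation is less easy than for a simple 4-methoxyphenyl ring, and the longer contact this requires gives these side paths more time. Fallback, setting out from 7 and returning at 9: oxidative 1,2-aryl migration with a trivalent iodine reagent, in which ring B, not the aroyl group, moves. Treating 7 with PhI(OAc)2 and TsOH·H2O in MeOH/HC(OMe)3 should give the β-keto acetal rac-1-[2,4-bis(benzyloxy)-5-methoxyphenyl]-3,3-dimethoxy-2-(3,4,5-trimethoxyphenyl)propan-1-one F1. Hydrolysis of the acetal with aqueous HCl in THF would return the route to 9.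

**Step 4.** Hydroperoxide addition may be slow, because the enone is deactivated by the alkoxy donors on both rings; long exposure to alkaline peroxide then invites retro-aldol cleavage and oxidative degradation. Fallback, setting out from 5 and returning at 8: α-bromination of 5 with PhNMe3Br3 in THF should give 1-[2,4-bis(benzyloxy)-5-methoxyphenyl]-2-bromoethan-1-one F4. A Darzens condensation of F4 with 6 (NaOEt, EtOH, 0 °C) would build the trans oxirane directly from the aldehyde, with no enone and no peroxide involved.

**Step 6.** Hydrogenation may go too far: reduction of the enolized aldehyde before ring closure, or of the C2=C3 bond once the chromenone has formed. Cleavage of the more hindered ortho benzyl ether may also lag and leave partly protected material. Fallback, setting out from 9 and returning at 11: non-reductive debenzylation with BCl3 and pentamethylbenzene as benzyl-cation scavenger in CH2Cl2 at −78 °C, followed by a methanolic HCl work-up. This should pass through the same hemiacetal 10 and makes no compound outside the list (entry F0).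

**Step 2.** Alkylation of the hydrogen-bonded ortho hydroxyl may stall at the monobenzyl ether, and forcing it risks C-benzylation of the electron-rich ring. Fallback, setting out from 1 and returning at 5, in which the acetyl group is introduced after protection so that no chelated phenol has to be alkylated. Benzylation of 1 with 4 and K2CO3 in DMF should give 2,4-bis(benzyloxy)-1-methoxybenzene F2. Bromination with N-bromosuccinimide in MeCN at 0 °C should occur para to one benzyloxy group and ortho to the other, giving 1,5-bis(benzyloxy)-2-bromo-4-methoxybenzene F3. Bromine–lithium exchange (n-BuLi, THF, −78 °C) and acylation with N-methoxy-N-methylacetamide would then give 5.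

## Further compounds

F1 | step 5 | rac-1-[2,4-bis(benzyloxy)-5-methoxyphenyl]-3,3-dimethoxy-2-(3,4,5-trimethoxyphenyl)propan-1-one | COC(OC)C(c1cc(OC)c(OC)c(OC)c1)C(=O)c1cc(OC)c(OCc2ccccc2)cc1OCc1ccccc1
F2 | step 2 | 2,4-bis(benzyloxy)-1-methoxybenzene | COc1ccc(OCc2ccccc2)cc1OCc1ccccc1
F3 | step 2 | 1,5-bis(benzyloxy)-2-bromo-4-methoxybenzene | COc1cc(Br)c(OCc2ccccc2)cc1OCc1ccccc1
F4 | step 4 | 1-[2,4-bis(benzyloxy)-5-methoxyphenyl]-2-bromoethan-1-one | COc1cc(C(=O)CBr)c(OCc2ccccc2)cc1OCc1ccccc1
F0 | step 6 | none | none
A1 | alternative 1 | 6,7-dimethoxy-3-(3,4,5-trimethoxyphenyl)chromen-4-one | COc1cc2c(=O)c(-c3cc(OC)c(OC)c(OC)c3)coc2cc1OC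
A2 | alternative 1 | 4,5-dimethoxy-2-(trimethylsilyl)phenyl trifluoromethanesulfonate | COc1cc(OS(=O)(=O)C(F)(F)F)c([Si](C)(C)C)cc1OC
A3 | alternative 1 | (E)-3-methoxy-2-(3,4,5-trimethoxyphenyl)prop-2-enoic acid | CO/C=C(/C(=O)O)c1cc(OC)c(OC)c(OC)c1
A4 | alternative 2 | rac-7-(benzyloxy)-6-methoxy-3-(3,4,5-trimethoxyphenyl)chroman-4-one | COc1cc2c(cc1OCc1ccccc1)OCC(c1cc(OC)c(OC)c(OC)c1)C2=O
A5 | alternative 2 | 1-[4-(benzyloxy)-2-hydroxy-5-methoxyphenyl]-2-(3,4,5-trimethoxyphenyl)prop-2-en-1-one | C=C(C(=O)c1cc(OC)c(OCc2ccccc2)cc1O)c1cc(OC)c(OC)c(OC)c1
A6 | alternative 2 | 1-[4-(benzyloxy)-2-hydroxy-5-methoxyphenyl]-2-(3,4,5-trimethoxyphenyl)ethan-1-one | COc1cc(C(=O)Cc2cc(OC)c(OC)c(OC)c2)c(O)cc1OCc1ccccc1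
A7 | alternative 3 | 7-(benzyloxy)-3-(4-hydroxy-3,5-dimethoxyphenyl)-6-methoxychromen-4-one | COc1cc2c(=O)c(-c3cc(OC)c(O)c(OC)c3)coc2cc1OCc1ccccc1
A8 | alternative 3 | (E)-1-[4-(benzyloxy)-2-hydroxy-5-methoxyphenyl]-3-(dimethylamino)prop-2-en-1-one | COc1cc(C(=O)/C=C/N(C)C)c(O)cc1OCc1ccccc1
A9 | alternative 3 | 2,6-dimethoxyphenol | COc1cccc(OC)c1O
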